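## Structural features

The target is a 2,3-diaryl-2,3-dihydro-1-benzofuran. Benzene ring A is fused through C3a and C7a to a dihydrofuran (O1, C2, C3) and carries a hydroxyl on C6 and an (E)-4-hydroxystyryl group on C4. C2 bears a 3,4-dihydroxyphenyl (catechol) ring and C3 a 3,5-dihydroxyphenyl ring; the two stereocentres are adjacent, both S, with the aryl groups trans. Ring A is 1,2,3,5-tetrasubstituted, and C3a lies between the oxygen-bearing C7a and the styryl-bearing C4, so the C3–C3a bond is hindered on both sides. The fragile elements are the C2–O1 bond (a benzylic ether para to a phenolic oxygen, which ionises under acid and opens to a quinone methide under base or oxidant), the doubly benzylic C3–H, the stilbene double bond, and six free phenols including a catechol. The real difficulty is C3: it carries no heteroatom, so its configuration must be set in a C–C bond-forming step and then relayed to C2, and any final deprotection must spare both the C2–O1 bond and the stilbene. The key step exploits that C2 is benzylic and para to O4 of the catechol ring, so this ring can be oxidised to a para-quinone methide with C2 as the exocyclic carbon, while O1 is a phenol oxygen of ring A held ortho to C3a where it can add to that carbon under the direction of C3.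

## Logic of the disconnections

21 to 20. Cut: the four O–benzyl bonds (both oxygens of the C3 aryl ring, O3 of the C2 aryl ring, O4 of the styryl ring). Reason: the catechol O3 and the stilbene O4 must be masked during the oxidation, and benzyl is preferred to methyl because it can be removed at −78 °C without hydrogen, whereas a warm Lewis-acid demethylation would endanger the C2–O1 bond and the stilbene. Gain: 20 is a stable compound with two free phenols. Demand: ether cleavage that neither ionises C2–O1 nor protonates the alkene.

20 to 18 (through 19). Cut: the O1–C2 bond, with formal addition of two hydrogens. Reason: C2 is benzylic and para to a phenol oxygen, and O1 is a phenol oxygen ortho to C3a, so the bond is the product of an oxa-conjugate addition to quinone methide 19. Gain: the heterocycle and the C2 stereocentre disappear; 18 has one stereocentre and a plain CH2 at C2. Demand: oxidation confined to one of three phenols, ring closure faster than tautomerisation of 19, and trans control from C3.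

18 to 17. Cut: three O–CH2OCH3 acetal bonds (on C7a, on C6, and on O4 of the future C2 aryl ring). Reason: these oxygens must be masked through the organometallic steps and freed without touching the benzyl ethers. The C6 hydroxyl is released as well because it cannot reach C2 and is a resorcinol-type phenol, so the two ring-A oxygens need no separate protecting groups. Demand: acid mild enough to leave the stilbene alone.

17 to 14 and 16. Cut: the C4–C(vinyl) bond. Reason: the styryl group is attached last on purpose. The preceding C–C bond is made through a primary radical at C2, and with an ortho styryl group present that radical would cyclise 5-exo onto the alkene; an aryl triflate at C4 offers no such path. Gain: two fragments, with the E geometry supplied by 16. Demand: cross-coupling next to a bulky secondary alkyl group.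

16 to 15. Cut: the C–B bond across the former triple bond. Gain: a one-step, atom-economical source of the (E)-alkenylboron partner. Demand: syn, anti-Markovnikov hydroboration.

14 to 7 and 10. Cut: the C2–C1(aryl) bond; the carboxyl carbon of 7 is given up in the same operation. Reason: this connects the catechol-type ring to a β,β-diarylpropanoic acid, the natural product of a conjugate addition. Gain: 7 has the stereocentre but no C2 aryl ring. Demand: the C2 radical must be captured before a 1,2-aryl shift, and the triflate must survive the nickel catalyst.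

10 to 9 to 8. Cut: one O–CH2OCH3 bond, then the C–Br bond. Gain: a commercial catechol monoether. Demand: bromination para to the free hydroxyl.

7 to 6 to 4. Cut: the O–SO2CF3 bond and the methyl ester C–O bond, which re-forms the lactone. Reason: the phenol liberated on opening the lactone is the position where the styryl group will stand, so it is turned into the triflate. The lactone thereby distinguishes the two ortho oxygens of a ring that comes from a symmetrical 1,3,5-trioxygenated pattern, which settles the regiochemistry of ring A without any electrophilic substitution. Demand: trapping of the phenol before it relactonises.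

4 to 2 and 3. Cut: the bond between the stereocentre and C1 of the 3,5-dioxygenated ring. Reason: this is the only stereocentre that a reagent must set, and the s-trans enoate of a coumarin is an established acceptor for chiral rhodium aryl species. Gain: an achiral lactone and a commercial boronic acid. Demand: insertion next to a peri alkoxy group.

2 to 1. Cut: two acetal O–C bonds. Gain: a commercial, symmetrical dihydroxy lactone. Demand: none beyond complete alkylation.

## Other disconnections considered

Alternative 1: The cut removes both aryl–carbon bonds of the C2–C3 unit at once and leaves ring A as the (E)-alkenylboronic ester A2. Forward, aryllithium A3 adds to boron, and the palladium aryl formed from triflate A4 (Pd(OAc)2, chiral bisphosphine) induces a 1,2-metallate shift. The two aryl groups add anti across the alkene and A1 results with boron on C2. Stereoretentive C–B oxidation, loss of the methoxymethyl group and an invertive ring closure would then give the trans-dihydrobenzofuran.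
- In its favour: two C–C bonds and both stereocentres arise in one catalytic enantioselective event, no carbon is excised and no radical is involved. In convergence and in step count to the diarylethane core it is the better plan. C2 arrives at the alcohol oxidation level, so the ring closure needs no oxidant, which is also better.
- Against it here: the migration terminus is attached to a 2,6-disubstituted aryl ring, far more hindered than the vinyl and β-alkyl alkenyl boron ate complexes on which the method rests. Direct aryl transfer from boron to palladium and a Heck reaction at the second double bond of A2 compete. A2 needs a separately solved 1,2,3,5-substitution pattern, and the closure requires clean inversion at a benzylic carbon that ionises easily.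
- Comparison: at C2 the two plans are equally dependent on C3. The chosen plan sets C3 with a reaction type established on coumarins and draws ring A from a symmetrical precursor, which decides for it.

Alternative 2: Ring A itself is taken apart at C3a–C7a, C4–C5 and C6–C7, leading to the 1,6-diyne A6 (an ethynyl ether on O1, an enyne on C3) and the alkynylboronic ester A7. Forward, Cp*RuCl(cod) couples the two alkynes of A6 to a ruthenacycle, A7 inserts, and reductive elimination gives A5. Benzene ring and dihydrofuran form together, and boron marks C6 for later oxidation.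
- In its favour: the crowded C3a/C4/C7a region is built by ring construction, so no regiochemistry of arene substitution arises. The step is redox-neutral and leaves a stilbene untouched. On these two points it is the equal or the better of the chosen plan.
- Against it: the stereochemical problem moves into open-chain A6, whose two adjacent stereocentres must be set first. The ethynyl ether of a secondary benzylic alcohol is hard to make and prone to thermal retro-ene fragmentation. The position of boron (C6 or C5) rests on modest steric and electronic differences, and the conjugated enyne offers its alkene to the metal.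
- Comparison: the way to A6 would be longer than the way to 18, so the chosen plan is judged better in step economy and in security of precedent; the alternative is better in the elegance of ring-A construction.

Alternative 3: The cut is the C3–C3a bond, read backwards as a 1,2-shift of the ring-A carbon, which turns ester A8 into flavanone A9, a protected natural (2S)-flavanone. Forward, acid and trimethyl orthoformate give the enol ether A10, PhI(OAc)2 (trivalent iodine) attacks its C3, and reductive loss of the iodine group is accompanied by migration of the aryl carbon. The pyranone contracts and the former carbonyl carbon becomes the methyl ester of A8.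
- In its favour: C2 comes from the chiral pool with the configuration needed, the trans relationship follows from the mechanism and the epimerisable ester, no transition metal is required, and the bicyclic core is reached in very few steps. On step count to the core and on cost it is better than the chosen plan, and the mechanism of its key step is as well established.
- Against it here: A8 has an ester on C3 where the target has an aryl ring, and an oxygen on C4 where it has a styryl group. A decarboxylative arylation at C3 (diastereocontrol from C2 only) and an oxygen-to-carbon exchange at C4 remain. 5-Oxygenated flavanones racemise by reversible opening of the pyranone ring under basic protection conditions, and the methyl ethers bring back a harsh final deprotection.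
- Comparison: the alternative starts with the wrong substituent at two positions and the added steps outweigh the short entry, whereas the chosen plan places every substituent in its final position.

Key step: step 11

Remark on the chemistry: the SMILES string is taken as the definition of the target (catechol ring on C2, 4-hydroxystyryl group on C4); the sense of induction in step 2 is assigned by analogy with the parent coumarin, and the antipodal ligand would be used if it proved opposite.

## Route

Step 1
Reactants: 1 5,7-dihydroxy-2H-chromen-2-one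
Product: 2 5,7-bis(methoxymethoxy)-2H-chromen-2-one
Conditions: MOMCl (2.5 equiv), iPr2NEt (3 equiv), DMF, 0 °C → rt
Reagents that add atoms: chloromethyl methyl ether, COCCl
Why: O-alkylation of both acidic phenols (acetal formation); the acetals survive the neutral aqueous rhodium step, bases and organozinc reagents and are later removed by mild acid without touching benzyl ethers.

Step 2
Reactants: 2 5,7-bis(methoxymethoxy)-2H-chromen-2-one; 3 [3,5-bis(benzyloxy)phenyl]boronic acid
Product: 4 (4S)-4-[3,5-bis(benzyloxy)phenyl]-5,7-bis(methoxymethoxy)-3,4-dihydro-2H-chromen-2-one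
Conditions: 3 (4 equiv), Rh(acac)(C2H4)2 (5 mol%), (S)-SEGPHOS (5.5 mol%), 1,4-dioxane/H2O 10:1, 60 °C
Reagents that add atoms: none
Why: Hayashi–Miyaura asymmetric 1,4-addition: the aryl group is transferred from boron to monovalent rhodium, inserts into the s-trans enoate of the lactone, and water protonates the oxa-π-allyl intermediate; the chiral bisphosphine selects the enantioface and sets C4 (the future C3) as S.

Step 3
Reactants: 4 (4S)-4-[3,5-bis(benzyloxy)phenyl]-5,7-bis(methoxymethoxy)-3,4-dihydro-2H-chromen-2-one
Product: 6 methyl (3S)-3-[3,5-bis(benzyloxy)phenyl]-3-[2,4-bis(methoxymethoxy)-6-{[(trifluoromethyl)sulfonyl]oxy}phenyl]propanoate, via hydroxy ester 5 (not isolated)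
Conditions: NaOMe (0.1 equiv), MeOH/THF, 0 °C; AcOH (0.1 equiv), concentrate; then Tf2O, pyridine, CH2Cl2, −20 → 0 °C
Reagents that add atoms: methanol, CO; trifluoromethanesulfonic anhydride, O=S(=O)(OS(=O)(=O)C(F)(F)F)C(F)(F)F
Why: Transesterification of the aryl ester lactone by methanol is downhill and frees exactly one phenol, which is sulfonylated at once so that it cannot relactonise; the stereocentre is β to the carbonyl and not acidic.

Step 4
Reactants: 6 methyl (3S)-3-[3,5-bis(benzyloxy)phenyl]-3-[2,4-bis(methoxymethoxy)-6-{[(trifluoromethyl)sulfonyl]oxy}phenyl]propanoate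
Product: 7 (3S)-3-[3,5-bis(benzyloxy)phenyl]-3-[2,4-bis(methoxymethoxy)-6-{[(trifluoromethyl)sulfonyl]oxy}phenyl]propanoic acid
Conditions: LiOH·H2O (3 equiv), THF/MeOH/H2O 3:1:1, 0 °C → rt; cold 1 M HCl to pH 4
Reagents that add atoms: lithium hydroxide, [Li+].[OH-]
Why: Saponification of an unhindered methyl ester by acyl–oxygen cleavage; the ortho-substituted, electron-rich aryl triflate should resist hydroxide at or below room temperature, and the capped phenol cannot relactonise.

Step 5
Reactants: 8 2-(benzyloxy)phenol
Product: 9 2-(benzyloxy)-4-bromophenol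
Conditions: NBS (1.0 equiv), MeCN, −20 → 0 °C
Reagents that add atoms: N-bromosuccinimide, O=C1CCC(=O)N1Br
Why: Electrophilic aromatic bromination para to the free hydroxyl, the strongest director, as with other catechol monoethers.

Step 6
Reactants: 9 2-(benzyloxy)-4-bromophenol
Product: 10 2-(benzyloxy)-4-bromo-1-(methoxymethoxy)benzene
Conditions: MOMCl (1.3 equiv), iPr2NEt (1.5 equiv), CH2Cl2, 0 °C → rt
Reagents that add atoms: chloromethyl methyl ether, COCCl
Why: O-alkylation; the acetal masks the one phenol of this ring that must be free in 18, survives halogen–lithium exchange and the arylzinc stage, and is released together with the ring-A acetals.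

Step 7
Reactants: 7 (3S)-3-[3,5-bis(benzyloxy)phenyl]-3-[2,4-bis(methoxymethoxy)-6-{[(trifluoromethyl)sulfonyl]oxy}phenyl]propanoic acid; 10 2-(benzyloxy)-4-bromo-1-(methoxymethoxy)benzene
Product: 14 2-{(1S)-2-[3-(benzyloxy)-4-(methoxymethoxy)phenyl]-1-[3,5-bis(benzyloxy)phenyl]ethyl}-3,5-bis(methoxymethoxy)phenyl trifluoromethanesulfonate, via aryllithium 11 (not isolated), via arylzinc chloride 12 (not isolated), via phthalimide ester 13 (not isolated)
Conditions: (a) 10, n-BuLi, THF, −78 °C; ZnCl2, −78 °C → rt; (b) 7, NHPI, DIC, DMAP (cat.), CH2Cl2, rt, then solvent switch to DMF; (c) a (3 equiv) + b, NiCl2(dme) (20 mol%; dme = 1,2-dimethoxyethane), 4,4'-di-tert-butyl-2,2'-bipyridine (40 mol%), THF/DMF, rt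
Reagents that add atoms: none
Why: Nickel-catalysed decarboxylative Negishi arylation of a redox-active ester: electron transfer from low-valent nickel to 13 releases CO2 and phthalimide anion, and the primary C2 radical is captured by aryl-nickel before reductive elimination forms the C(sp3)–C(sp2) bond. No alkene is present, so the radical has no cyclisation path, and bipyridine-ligated zerovalent nickel should insert only slowly into the hindered aryl triflate. The stereocentre is β to the radical and untouched.

Step 8
Reactants: 15 1-(benzyloxy)-4-ethynylbenzene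
Product: 16 2-{(E)-2-[4-(benzyloxy)phenyl]ethenyl}-4,4,5,5-tetramethyl-1,3,2-dioxaborolane
Conditions: HBpin (1.1 equiv), Cp2Zr(H)Cl (5 mol%), Et3N (10 mol%), neat, 60 °C
Reagents that add atoms: pinacolborane, B1OC(C)(C)C(C)(C)O1
Why: Zirconium-catalysed hydroboration of a terminal alkyne (hydrozirconation, then boron–zirconium exchange); syn, anti-Markovnikov addition fixes the E geometry.

Step 9
Reactants: 14 2-{(1S)-2-[3-(benzyloxy)-4-(methoxymethoxy)phenyl]-1-[3,5-bis(benzyloxy)phenyl]ethyl}-3,5-bis(methoxymethoxy)phenyl trifluoromethanesulfonate; 16 2-{(E)-2-[4-(benzyloxy)phenyl]ethenyl}-4,4,5,5-tetramethyl-1,3,2-dioxaborolane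
Product: 17 1-{(1S)-2-[3-(benzyloxy)-4-(methoxymethoxy)phenyl]-1-[3,5-bis(benzyloxy)phenyl]ethyl}-2-{(E)-2-[4-(benzyloxy)phenyl]ethenyl}-4,6-bis(methoxymethoxy)benzene
Conditions: 16 (1.5 equiv), Pd(OAc)2 (5 mol%), SPhos (10 mol%), K3PO4 (3 equiv), THF/H2O 10:1, 60 °C
Reagents that add atoms: none
Why: Suzuki–Miyaura coupling: zerovalent palladium inserts into the C–OTf bond, the alkenyl group is transferred from boron with retention of the E geometry, and reductive elimination forms the C4–vinyl bond; the bulky biarylphosphine copes with the ortho secondary alkyl group.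

Step 10
Reactants: 17 1-{(1S)-2-[3-(benzyloxy)-4-(methoxymethoxy)phenyl]-1-[3,5-bis(benzyloxy)phenyl]ethyl}-2-{(E)-2-[4-(benzyloxy)phenyl]ethenyl}-4,6-bis(methoxymethoxy)benzene
Product: 18 4-{(1S)-2-[3-(benzyloxy)-4-hydroxyphenyl]-1-[3,5-bis(benzyloxy)phenyl]ethyl}-5-{(E)-2-[4-(benzyloxy)phenyl]ethenyl}benzene-1,3-diol
Conditions: HCl (2 M), MeOH/THF 1:1, 40 °C
Reagents that add atoms: none
Why: Acid-catalysed acetal exchange with methanol removes the three methoxymethyl groups; benzyl ethers are stable, and dilute acid at this temperature should not protonate the stilbene.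

Step 11
Reactants: 18 4-{(1S)-2-[3-(benzyloxy)-4-hydroxyphenyl]-1-[3,5-bis(benzyloxy)phenyl]ethyl}-5-{(E)-2-[4-(benzyloxy)phenyl]ethenyl}benzene-1,3-diol
Product: 20 2-(benzyloxy)-4-[(2S,3S)-3-[3,5-bis(benzyloxy)phenyl]-4-{(E)-2-[4-(benzyloxy)phenyl]ethenyl}-6-hydroxy-2,3-dihydro-1-benzofuran-2-yl]phenol, via quinone methide 19 (not isolated)
Conditions: Ag2O (1.1 equiv), toluene/acetone 2:1 (0.01 M), rt, dark, N2
Reagents that add atoms: none
Why: Ag2O takes one electron and a proton from the catechol-monoether phenol of 18, the most electron-rich of the three phenols, and further oxidation or disproportionation of the phenoxyl radical with loss of a benzylic C2 hydrogen gives the para-quinone methide 19. The closest known reaction types are the Ag2O oxidation of 4-alkyl-2-alkoxyphenols to para-quinone methides and the phenol-to-quinone-methide closure that completes phenylcoumaran formation from propenylphenols. The C7a hydroxyl of ring A then adds to the exocyclic carbon in a 5-exo-trig oxa-conjugate (1,6-) addition, which rearomatises the ring, forms the O1–C2 bond and closes the dihydrofuran. The new stereocentre C2 is controlled by C3: in the envelope-like transition state the C2 aryl group turns away from the C3 aryl group, and the trans isomer is also the more stable one, so (2S,3S) is expected from (S)-18. Chemoselectivity should follow from the lower oxidation potential of the guaiacol-type phenol compared with the two resorcinol-type hydroxyls, and from benzyl protection of the stilbene oxygen, which excludes 4-hydroxystilbene radical chemistry. The closure must outrun tautomerisation of 19 to a triarylethene that would erase C3, which the ortho hydroxyl placed five atoms from the electrophilic carbon should ensure, and over-oxidation of 20 is limited by near-stoichiometric oxidant at high dilution. The free C6 hydroxyl cannot reach C2 and so cannot compete as the nucleophile.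

Step 12
Reactants: 20 2-(benzyloxy)-4-[(2S,3S)-3-[3,5-bis(benzyloxy)phenyl]-4-{(E)-2-[4-(benzyloxy)phenyl]ethenyl}-6-hydroxy-2,3-dihydro-1-benzofuran-2-yl]phenol
Product: 21 4-[(2S,3S)-3-(3,5-dihydroxyphenyl)-6-hydroxy-4-[(E)-2-(4-hydroxyphenyl)ethenyl]-2,3-dihydro-1-benzofuran-2-yl]benzene-1,2-diol
Conditions: BCl3 (1 M in CH2Cl2, 10 equiv), C6HMe5 (15 equiv), CH2Cl2, −78 °C; MeOH quench at −78 °C, then water
Reagents that add atoms: none
Why: Lewis-acid cleavage of aryl benzyl ethers with a cation scavenger: BCl3 activates the ether oxygen and pentamethylbenzene takes up the benzyl group by Friedel–Crafts alkylation, so the polyphenol is not C-benzylated; at −78 °C the C2–O1 bond and the stilbene should remain intact, and neither stereocentre is touched.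

## Compound list

1 | 5,7-dihydroxy-2H-chromen-2-one | O=C1C=Cc2c(O)cc(O)cc2O1 | starting material
2 | 5,7-bis(methoxymethoxy)-2H-chromen-2-one | O=C1C=Cc2c(OCOC)cc(OCOC)cc2O1 | intermediate
3 | [3,5-bis(benzyloxy)phenyl]boronic acid | OB(O)c1cc(OCc2ccccc2)cc(OCc2ccccc2)c1 | starting material
4 | (4S)-4-[3,5-bis(benzyloxy)phenyl]-5,7-bis(methoxymethoxy)-3,4-dihydro-2H-chromen-2-one | O=C1C[C@@H](c2cc(OCc3ccccc3)cc(OCc3ccccc3)c2)c2c(OCOC)cc(OCOC)cc2O1 | intermediate
5 | methyl (3S)-3-[3,5-bis(benzyloxy)phenyl]-3-[2-hydroxy-4,6-bis(methoxymethoxy)phenyl]propanoate | COC(=O)C[C@@H](c1cc(OCc2ccccc2)cc(OCc2ccccc2)c1)c1c(O)cc(OCOC)cc1OCOC | intermediate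
6 | methyl (3S)-3-[3,5-bis(benzyloxy)phenyl]-3-[2,4-bis(methoxymethoxy)-6-{[(trifluoromethyl)sulfonyl]oxy}phenyl]propanoate | COC(=O)C[C@@H](c1cc(OCc2ccccc2)cc(OCc2ccccc2)c1)c1c(OS(=O)(=O)C(F)(F)F)cc(OCOC)cc1OCOC | intermediate
7 | (3S)-3-[3,5-bis(benzyloxy)phenyl]-3-[2,4-bis(methoxymethoxy)-6-{[(trifluoromethyl)sulfonyl]oxy}phenyl]propanoic acid | OC(=O)C[C@@H](c1cc(OCc2ccccc2)cc(OCc2ccccc2)c1)c1c(OS(=O)(=O)C(F)(F)F)cc(OCOC)cc1OCOC | intermediate
8 | 2-(benzyloxy)phenol | Oc1ccccc1OCc1ccccc1 | starting material
9 | 2-(benzyloxy)-4-bromophenol | Oc1ccc(Br)cc1OCc1ccccc1 | intermediate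
10 | 2-(benzyloxy)-4-bromo-1-(methoxymethoxy)benzene | COCOc1ccc(Br)cc1OCc1ccccc1 | intermediate
11 | [3-(benzyloxy)-4-(methoxymethoxy)phenyl]lithium | [Li]c1ccc(OCOC)c(OCc2ccccc2)c1 | intermediate
12 | [3-(benzyloxy)-4-(methoxymethoxy)phenyl]zinc chloride | Cl[Zn]c1ccc(OCOC)c(OCc2ccccc2)c1 | intermediate
13 | 1,3-dioxo-1,3-dihydro-2H-isoindol-2-yl (3S)-3-[3,5-bis(benzyloxy)phenyl]-3-[2,4-bis(methoxymethoxy)-6-{[(trifluoromethyl)sulfonyl]oxy}phenyl]propanoate | O=C(C[C@@H](c1cc(OCc2ccccc2)cc(OCc2ccccc2)c1)c1c(OS(=O)(=O)C(F)(F)F)cc(OCOC)cc1OCOC)ON1C(=O)c2ccccc2C1=O | intermediate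
14 | 2-{(1S)-2-[3-(benzyloxy)-4-(methoxymethoxy)phenyl]-1-[3,5-bis(benzyloxy)phenyl]ethyl}-3,5-bis(methoxymethoxy)phenyl trifluoromethanesulfonate | COCOc1ccc(C[C@@H](c2cc(OCc3ccccc3)cc(OCc3ccccc3)c2)c2c(OS(=O)(=O)C(F)(F)F)cc(OCOC)cc2OCOC)cc1OCc1ccccc1 | intermediate
15 | 1-(benzyloxy)-4-ethynylbenzene | C#Cc1ccc(OCc2ccccc2)cc1 | starting material
16 | 2-{(E)-2-[4-(benzyloxy)phenyl]ethenyl}-4,4,5,5-tetramethyl-1,3,2-dioxaborolane | CC1(C)OB(/C=C/c2ccc(OCc3ccccc3)cc2)OC1(C)C | intermediate
17 | 1-{(1S)-2-[3-(benzyloxy)-4-(methoxymethoxy)phenyl]-1-[3,5-bis(benzyloxy)phenyl]ethyl}-2-{(E)-2-[4-(benzyloxy)phenyl]ethenyl}-4,6-bis(methoxymethoxy)benzene | COCOc1ccc(C[C@@H](c2cc(OCc3ccccc3)cc(OCc3ccccc3)c2)c2c(/C=C/c3ccc(OCc4ccccc4)cc3)cc(OCOC)cc2OCOC)cc1OCc1ccccc1 | intermediate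
18 | 4-{(1S)-2-[3-(benzyloxy)-4-hydroxyphenyl]-1-[3,5-bis(benzyloxy)phenyl]ethyl}-5-{(E)-2-[4-(benzyloxy)phenyl]ethenyl}benzene-1,3-diol | Oc1ccc(C[C@@H](c2cc(OCc3ccccc3)cc(OCc3ccccc3)c2)c2c(/C=C/c3ccc(OCc4ccccc4)cc3)cc(O)cc2O)cc1OCc1ccccc1 | intermediate
19 | 2-(benzyloxy)-4-{(2S)-2-[3,5-bis(benzyloxy)phenyl]-2-(2-{(E)-2-[4-(benzyloxy)phenyl]ethenyl}-4,6-dihydroxyphenyl)ethylidene}cyclohexa-2,5-dien-1-one | O=C1C=CC(=C[C@@H](c2cc(OCc3ccccc3)cc(OCc3ccccc3)c2)c2c(/C=C/c3ccc(OCc4ccccc4)cc3)cc(O)cc2O)C=C1OCc1ccccc1 | intermediate
20 | 2-(benzyloxy)-4-[(2S,3S)-3-[3,5-bis(benzyloxy)phenyl]-4-{(E)-2-[4-(benzyloxy)phenyl]ethenyl}-6-hydroxy-2,3-dihydro-1-benzofuran-2-yl]phenol | c1ccccc1COc1ccc(/C=C/c2cc(O)cc3c2[C@H](c2cc(OCc4ccccc4)cc(OCc4ccccc4)c2)[C@@H](c2ccc(O)c(OCc4ccccc4)c2)O3)cc1 | intermediate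
21 | 4-[(2S,3S)-3-(3,5-dihydroxyphenyl)-6-hydroxy-4-[(E)-2-(4-hydroxyphenyl)ethenyl]-2,3-dihydro-1-benzofuran-2-yl]benzene-1,2-diol | Oc1ccc(/C=C/c2cc(O)cc3c2[C@H](c2cc(O)cc(O)c2)[C@@H](c2ccc(O)c(O)c2)O3)cc1 | target

## Step count and least certain steps

Total step count: 12 (steps 5, 6 and 8 are branch steps). Longest linear sequence: 9 steps (steps 1, 2, 3, 4, 7, 9, 10, 11, 12).

Step 11 (key step). Most likely failure: one-electron side reactions of the phenoxyl radical, because the quinone methide must be made by C–H oxidation and not by radical coupling. These are coupling through the unsubstituted position ortho to the phenol, addition of the radical or of the quinone methide to the electron-rich styrene double bond of a second molecule, and further oxidation of the cyclised phenol. Fallback: run the oxidative ring closure before the styryl group is introduced. It sets out from 14. Removal of the three acetals as in step 10 gives the triflate triphenol F1. Ag2O oxidation as in step 11 passes through the quinone methide F2 and closes the ring to the benzofuranyl triflate F3, with no alkene present during the oxidation. A Suzuki–Miyaura coupling of F3 with 16 under the conditions of step 9 (one extra equivalent of base per free phenol) installs the styryl group, and the fallback comes back to the route at 20.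

Step 2. Most likely failure: slow insertion into the C3=C4 bond, because the peri alkoxy group and two donor oxygens make the lactone a hindered, electron-rich acceptor, so that protodeboronation of 3 uses up the aryl donor first. Fallback: separate C–C bond formation from stereocontrol. It sets out from 2 and 3. An oxidative Heck arylation (Pd(OAc)2, 1,10-phenanthroline, O2, DMF, 80 °C) gives the achiral 4-arylcoumarin F4. A copper hydride-catalysed asymmetric conjugate reduction (Cu(OAc)2, the enantiomer of DTBM-SEGPHOS that leads to the S product, diethoxymethylsilane, t-BuOH, toluene) then sets the stereocentre, and the fallback comes back at 4.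

Step 7. Most likely failure: loss of the aryl triflate by oxidative addition to zerovalent nickel and aryl–aryl coupling with 12, in competition with single-electron reduction of 13. A slower neophyl-type 1,2-aryl shift of the 2,2-diarylethyl radical is the second concern. Fallback: carry the ring-A oxygen through the radical coupling as a silyl ether and make the triflate afterwards. It sets out from 4. Methanolysis as in step 3 to 5 and silylation (TIPSOTf, 2,6-lutidine, CH2Cl2) give the silyl ether ester F5, and saponification gives the acid F6. Activation to the phthalimide ester F7 and nickel-catalysed coupling with 12 as in step 7 give the triarylethane silyl ether F8. Buffered fluoride (TBAF, AcOH, THF) frees the phenol F9, and triflation (Tf2O, pyridine) comes back to the route at 14.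

Step 12. Most likely failure: Lewis-acid ionisation of the C2–O1 bond (epimerisation or ring opening), or acid-induced cyclisation of the stilbene onto a neighbouring ring, while four ethers are being cleaved. Fallback: exchange benzyl for silyl under neutral conditions and then use fluoride. It sets out from 20. Pd(OAc)2-catalysed transfer of the benzyl groups to triethylsilane (Et3SiH, Et3N, CH2Cl2, rt), a method that spares alkenes, gives the tetrakis(triethylsilyl) ether F10; any silylation of the two free phenols is harmless. Desilylation with TBAF buffered with AcOH at 0 °C gives 21, where the fallback comes back.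

## Further compounds

F1 | step 11 | 2-{(1S)-2-[3-(benzyloxy)-4-hydroxyphenyl]-1-[3,5-bis(benzyloxy)phenyl]ethyl}-3,5-dihydroxyphenyl trifluoromethanesulfonate | Oc1ccc(C[C@@H](c2cc(OCc3ccccc3)cc(OCc3ccccc3)c2)c2c(OS(=O)(=O)C(F)(F)F)cc(O)cc2O)cc1OCc1ccccc1
F2 | step 11 | 2-{(1S)-2-[3-(benzyloxy)-4-oxocyclohexa-2,5-dien-1-ylidene]-1-[3,5-bis(benzyloxy)phenyl]ethyl}-3,5-dihydroxyphenyl trifluoromethanesulfonate | O=C1C=CC(=C[C@@H](c2cc(OCc3ccccc3)cc(OCc3ccccc3)c2)c2c(OS(=O)(=O)C(F)(F)F)cc(O)cc2O)C=C1OCc1ccccc1
F3 | step 11 | (2S,3S)-2-[3-(benzyloxy)-4-hydroxyphenyl]-3-[3,5-bis(benzyloxy)phenyl]-6-hydroxy-2,3-dihydro-1-benzofuran-4-yl trifluoromethanesulfonate | O=S(=O)(Oc1cc(O)cc2c1[C@H](c1cc(OCc3ccccc3)cc(OCc3ccccc3)c1)[C@@H](c1ccc(O)c(OCc3ccccc3)c1)O2)C(F)(F)F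
F4 | step 2 | 4-[3,5-bis(benzyloxy)phenyl]-5,7-bis(methoxymethoxy)-2H-chromen-2-one | O=C1C=C(c2cc(OCc3ccccc3)cc(OCc3ccccc3)c2)c2c(OCOC)cc(OCOC)cc2O1
F5 | step 7 | methyl (3S)-3-[3,5-bis(benzyloxy)phenyl]-3-{2,4-bis(methoxymethoxy)-6-[(triisopropylsilyl)oxy]phenyl}propanoate | COC(=O)C[C@@H](c1cc(OCc2ccccc2)cc(OCc2ccccc2)c1)c1c(O[Si](C(C)C)(C(C)C)C(C)C)cc(OCOC)cc1OCOC
F6 | step 7 | (3S)-3-[3,5-bis(benzyloxy)phenyl]-3-{2,4-bis(methoxymethoxy)-6-[(triisopropylsilyl)oxy]phenyl}propanoic acid | OC(=O)C[C@@H](c1cc(OCc2ccccc2)cc(OCc2ccccc2)c1)c1c(O[Si](C(C)C)(C(C)C)C(C)C)cc(OCOC)cc1OCOC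
F7 | step 7 | 1,3-dioxo-1,3-dihydro-2H-isoindol-2-yl (3S)-3-[3,5-bis(benzyloxy)phenyl]-3-{2,4-bis(methoxymethoxy)-6-[(triisopropylsilyl)oxy]phenyl}propanoate | O=C(C[C@@H](c1cc(OCc2ccccc2)cc(OCc2ccccc2)c1)c1c(O[Si](C(C)C)(C(C)C)C(C)C)cc(OCOC)cc1OCOC)ON1C(=O)c2ccccc2C1=O
F8 | step 7 | (2-{(1S)-2-[3-(benzyloxy)-4-(methoxymethoxy)phenyl]-1-[3,5-bis(benzyloxy)phenyl]ethyl}-3,5-bis(methoxymethoxy)phenoxy)tri(propan-2-yl)silane | COCOc1ccc(C[C@@H](c2cc(OCc3ccccc3)cc(OCc3ccccc3)c2)c2c(O[Si](C(C)C)(C(C)C)C(C)C)cc(OCOC)cc2OCOC)cc1OCc1ccccc1
F9 | step 7 | 2-{(1S)-2-[3-(benzyloxy)-4-(methoxymethoxy)phenyl]-1-[3,5-bis(benzyloxy)phenyl]ethyl}-3,5-bis(methoxymethoxy)phenol | COCOc1ccc(C[C@@H](c2cc(OCc3ccccc3)cc(OCc3ccccc3)c2)c2c(O)cc(OCOC)cc2OCOC)cc1OCc1ccccc1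
F10 | step 12 | 4-[(2S,3S)-3-{3,5-bis[(triethylsilyl)oxy]phenyl}-6-hydroxy-4-[(E)-2-{4-[(triethylsilyl)oxy]phenyl}ethenyl]-2,3-dihydro-1-benzofuran-2-yl]-2-[(triethylsilyl)oxy]phenol | CC[Si](CC)(CC)Oc1ccc(/C=C/c2cc(O)cc3c2[C@H](c2cc(O[Si](CC)(CC)CC)cc(O[Si](CC)(CC)CC)c2)[C@@H](c2ccc(O)c(O[Si](CC)(CC)CC)c2)O3)cc1
A1 | alternative 1 | 2-[(1R,2S)-1-(3,4-dimethoxyphenyl)-2-(3,5-dimethoxyphenyl)-2-{4-methoxy-2-(methoxymethoxy)-6-[(E)-2-(4-methoxyphenyl)ethenyl]phenyl}ethyl]-4,4,5,5-tetramethyl-1,3,2-dioxaborolane | COc1ccc(/C=C/c2cc(OC)cc(OCOC)c2[C@H](c2cc(OC)cc(OC)c2)[C@@H](B2OC(C)(C)C(C)(C)O2)c2ccc(OC)c(OC)c2)cc1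
A2 | alternative 1 | 2-[(E)-2-{4-methoxy-2-(methoxymethoxy)-6-[(E)-2-(4-methoxyphenyl)ethenyl]phenyl}ethenyl]-4,4,5,5-tetramethyl-1,3,2-dioxaborolane | COc1ccc(/C=C/c2cc(OC)cc(OCOC)c2/C=C/B2OC(C)(C)C(C)(C)O2)cc1
A3 | alternative 1 | (3,4-dimethoxyphenyl)lithium | [Li]c1ccc(OC)c(OC)c1
A4 | alternative 1 | 3,5-dimethoxyphenyl trifluoromethanesulfonate | COc1cc(OC)cc(OS(=O)(=O)C(F)(F)F)c1
A5 | alternative 2 | 2-[(2S,3S)-2-(3,4-dimethoxyphenyl)-3-(3,5-dimethoxyphenyl)-4-[(E)-2-(4-methoxyphenyl)ethenyl]-2,3-dihydro-1-benzofuran-6-yl]-4,4,5,5-tetramethyl-1,3,2-dioxaborolane | COc1ccc(/C=C/c2cc(B4OC(C)(C)C(C)(C)O4)cc3c2[C@H](c2cc(OC)cc(OC)c2)[C@@H](c2ccc(OC)c(OC)c2)O3)cc1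
A6 | alternative 2 | 4-[(1S,2S,5E)-2-(3,5-dimethoxyphenyl)-1-(ethynyloxy)-6-(4-methoxyphenyl)hex-5-en-3-yn-1-yl]-1,2-dimethoxybenzene | C#CO[C@H](c1ccc(OC)c(OC)c1)[C@@H](c1cc(OC)cc(OC)c1)C#C/C=C/c1ccc(OC)cc1
A7 | alternative 2 | 2-ethynyl-4,4,5,5-tetramethyl-1,3,2-dioxaborolane | C#CB1OC(C)(C)C(C)(C)O1
A8 | alternative 3 | methyl (2S,3S)-4-(benzyloxy)-2-(3,4-dimethoxyphenyl)-6-methoxy-2,3-dihydro-1-benzofuran-3-carboxylate | c1ccccc1COc2cc(OC)cc3c2[C@H](C(=O)OC)[C@@H](c2ccc(OC)c(OC)c2)O3
A9 | alternative 3 | (2S)-5-(benzyloxy)-2-(3,4-dimethoxyphenyl)-7-methoxy-2,3-dihydro-4H-chromen-4-one | O=C1C[C@@H](c2ccc(OC)c(OC)c2)Oc2cc(OC)cc(OCc3ccccc3)c12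
A10 | alternative 3 | (2S)-5-(benzyloxy)-2-(3,4-dimethoxyphenyl)-4,7-dimethoxy-2H-chromene | COC1=C[C@@H](c2ccc(OC)c(OC)c2)Oc2cc(OC)cc(OCc3ccccc3)c12
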